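## Analysis of the target

- The target is a C50 carotenoid (C50H72O). Two 2-alkylated ε-end groups are joined by an all-E chain of 18 carbons (C7 to C7') with nine conjugated double bonds and methyl groups on C9, C13, C13' and C9'.
- Each ring is a cyclohexene with a CMe2 carbon (C1), a C4=C5 double bond bearing the C5 methyl, and the chain on C6. Ring A carries a 3-methylbut-2-enyl group on C2; ring B carries an (E)-4-hydroxy-3-methylbut-2-enyl group on C2'.
- The structure has four stereocentres. Ring A is (2S,6R), with the C2 arm and the C6 chain cis. Ring B is (2'R,6'S), with arm and chain trans.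
- The two C2 centres have the same spatial sense; the letter changes only because the hydroxyl lifts the ring-B arm above C3 in CIP rank. The two C6 centres are opposite, so the rings are C6 epimers of one another apart from the hydroxyl.
- Sensitive points are the polyene (light, oxygen, acid), the primary allylic alcohol, the prenyl-type alkenes, and the C6–H bonds. Each C6–H is allylic twice over, and any drift of C4=C5 into conjugation erases that centre.
- The synthesis is hard for two reasons. Each ring has a quaternary C1 between two stereocentres. The two halves differ in both arm and relative configuration, so nothing can be made by dimerisation and the chain must be grown from two different ends.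
- The strategy rests on C2. It is bonded to the arm CH2, the ring CH2 (C3) and C1 with its two methyls. This is the pattern of C4 of limonene (two ring CH2 groups and an isopropenyl group). Because C2 has the same sense in both rings, one enantiomer, (R)-limonene, can serve both.

## Retrosynthetic reasoning

**29 to 28.** The hydroxyl of 29 is traced back to the ethyl ester 28, so the last step is a reduction at a remote carbonyl. A free primary allylic alcohol would not survive the acidic phosphonium salt formation needed earlier; an α,β-unsaturated ester does, and its E geometry comes from a stabilised ylide.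

**28 to 23 and 26; 26 to 18 and 24.** The chain is cut at C11'=C12' and then at C11=C12. Both are disubstituted double bonds next to the methyl-bearing ends of the symmetrical C10 dialdehyde 24, so each cut gives a primary allylic phosphonium salt (18, 23) and an unhindered, non-enolisable aldehyde (24, then 26). A central C15=C15' cut would need two different C25 halves. A cut at C7=C8 would put an epimerisable aldehyde on C6. Using 24 twice, one end at a time, allows the two different end groups.

**18 and 23 to 14.** In both salts the C–P bond and the C9=C10 bond come from a tertiary vinyl carbinol (17, 22) by allylic transposition, and the carbinol comes from a C9 methyl ketone. The arm double bond comes from an aldehyde (16, 21) by Wittig olefination. Both series therefore converge on one ketone, 14, with a two-carbon oxygenated arm on C2. Ring B needs only inversion at C6 (14 to 19), which is γ to the enone carbonyl. The vinyl addition is placed before the arm is touched, so the ketone is masked while the arm is oxidised and olefinated.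

**14 to 11 (key disconnection).** The ring is opened at C1–C6. In the forward sense a tertiary cation at C1, generated from an isopropenyl group, is captured by the C5=C6 bond of a dienone, and C4 loses a proton. This cut removes the quaternary carbon problem, because C1 arrives as an sp2 carbon with both methyls. It reduces the ring to an acyclic chain with one stereocentre, C2, which must then control C6. No other single cut leaves all carbons in place at the right oxidation level.

**11 to 10 to 6 and 7.** The dienone is traced back to the β-allenic ketone 10 by a prototropic shift. Ketone 10 comes from a [3,3] shift that forms C7–C8 from the tertiary propargylic alcohol 6 and the enol ether 7. This adds the three-carbon ketone unit to a methyl ketone in two operations. Its weakness is that C5=C6 is formed without geometric control, and this has to be dealt with by separation.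

**6 to 5 to 4 to 3 to 1.** The propargylic alcohol comes from acetylide addition to a methyl ketone (4 to 5), followed by selective acetylation of the primary hydroxyl (5 to 6). Ketone and primary alcohol come from the keto aldehyde 3, which is (R)-limonene 1 with its ring double bond cleaved. The ring cleavage turns C4 of 1 into C2 of the carotenoid rings. The isopropenyl group becomes C1 with its methyls, the ketone side becomes C3–C5 with the C5 methyl, and the aldehyde side becomes the first two arm carbons.

## Alternatives that were turned down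

**Alternative 1: ring contraction of a vinyl lactone by Ireland–Claisen rearrangement (C2–C3 bond).**
- Disconnection: the ring is opened at C2–C3 to the six-membered lactone A2, which carries a vinyl and a methyl group on the carbinol carbon.
- Forward key step: LiN(i-Pr)2 and Me3SiCl give the silyl ketene acetal, whose [3,3] shift is forced through a boat by the lactone ring. It gives the acid A1, with the carboxyl on C2, C4=C5 in place and a benzyloxymethyl group on C6.
- For it: the rearrangement is suprafacial and stereospecific, so the cis relation of C2 and C6 and the position of the double bond are fixed by mechanism. No cation is involved. On these two points it is stronger than the chosen route.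
- Against it: A2 needs an enantioselective synthesis of two adjacent centres, one a tertiary carbinol next to the quaternary carbon. After the key step the carboxyl carbon is only C1'' of the arm, so four carbons must still be added at a hindered position. C7 must be freed from a benzyl ether without hydrogenation, oxidised to an epimerisable aldehyde and extended. Ring B needs a second lactone or an epimerisation.
- Comparison: the chosen route gives up mechanistic certainty at C6 and gains step economy. The ring, its three methyls and two arm carbons come from limonene in seven steps with both appendages at a useful oxidation level, and one intermediate serves both rings.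

**Alternative 2: vinylcarbenoid [4+3] cycloaddition on a dimethylcyclopentadiene (C5–C6 and C2–C3 bonds).**
- Disconnection: the ring is taken back to the bicyclo[3.2.1]octadiene A3, and this to the vinyldiazo ester A4 and the silyloxy diene A5.
- Forward key step: the divalent rhodium catalyst Rh2(DOSP)4 (dirhodium tetrakis[N-(dodecylbenzenesulfonyl)prolinate], whichever enantiomer leads to A3 as drawn) converts A4 into a vinylcarbenoid. This cyclopropanates the silyl enol ether double bond of A5, and a Cope rearrangement of the divinylcyclopropane gives A3.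
- For it: both stereocentres are set in one step under catalyst control, the cis relation is enforced by the bicycle, and either enantiomer is available. In absolute and relative stereocontrol it is stronger than the chosen route.
- Against it: C5 arrives as a methyl ester and has to be reduced to a methyl group over several steps. Cleaving the silyl enol ether bridge leaves a formyl group on C2 and a carboxyl group on C6, so three carbonyl groups must be told apart. The arm again starts from one carbon. Both faces of the diene carry a methyl group of the CMe2 bridge, which should slow the carbenoid addition. Ring B still needs an epimerisation.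
- Comparison: the chosen route has no redox corrections on ring carbons and uses an inexpensive chiral-pool starting material; its stereocontrol at C6 rests on a conformational preference and not on a catalyst.

**Alternative 3: ring-closing metathesis with selection between two allyl groups (C4=C5 bond).**
- Disconnection: the ring is opened at C4=C5 to the triene A7, in which C6 carries the isopropenyl group and C2 carries two diastereotopic allyl groups.
- Forward key step: the second-generation Grubbs catalyst RuCl2(=CHPh)(H2IMes)(PCy3) joins the isopropenyl group with one allyl group to give the trans ether A6.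
- For it: conditions are neutral, the double bond position is unambiguous, the trans ring B is formed directly, and the leftover allyl group could become the prenyl arm in a single cross-metathesis. The last point is shorter than the arm elaboration of the chosen route.
- Against it: the two allyl groups on C2 form a hepta-1,6-diene, which should close to the cyclopentene A8 much faster than either allyl group reaches the hindered isopropenyl group next to the quaternary carbon. The choice between the allyl groups, which sets C2, rests on a modest bias across a quaternary centre. C6 must be set beforehand by a separate asymmetric synthesis of A7. The cis ring A is not accessible this way.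
- Comparison: the chosen route has no competing ring closure of this kind, takes its stereocentre from the chiral pool, and reaches both relative configurations from one compound.

Key step: step 7

Remark: carotenoid numbering is used for all intermediates (C1 = CMe2, C2 = carbon bearing the arm, C6 = carbon bearing the chain, primes for ring B); cis and trans refer to the C2 arm and the C6 side chain.

## Route

Step 1
Reactants: 1 (R)-(+)-limonene
Product: 3 (3R)-6-oxo-3-(prop-1-en-2-yl)heptanal, via limonene secondary ozonide 2 (not isolated)
Conditions: O3 (1.0 equiv, Sudan Red 7B end point), CH2Cl2, −78 °C; then PPh3, −78 °C → rt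
Reagents that add atoms: ozone, [O-][O+]=O
Why: Ozonolysis with reductive work-up; the trisubstituted ring alkene is more electron-rich than the 1,1-disubstituted isopropenyl group and should be consumed first when ozone is dosed to one equivalent. The stereocentre is not touched.

Step 2
Reactants: 3 (3R)-6-oxo-3-(prop-1-en-2-yl)heptanal
Product: 4 (5R)-7-hydroxy-5-(prop-1-en-2-yl)heptan-2-one
Conditions: NaBH(OAc)3 (1.5 equiv), PhMe, 80 °C; aq. NaHCO3
Reagents that add atoms: none
Why: Chemoselective hydride reduction: NaBH(OAc)3 is a weak donor that reduces aldehydes and leaves ketones. Compound 3 is used crude because it is prone to intramolecular aldol condensation.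

Step 3
Reactants: 4 (5R)-7-hydroxy-5-(prop-1-en-2-yl)heptan-2-one
Product: 5 (6R)-3-methyl-6-(prop-1-en-2-yl)oct-1-yne-3,8-diol (C3 epimers)
Conditions: HC≡CMgBr (3 equiv), THF, 0 °C → rt; aq. NH4Cl
Reagents that add atoms: ethynylmagnesium bromide, C#C[Mg]Br
Why: Grignard 1,2-addition to the methyl ketone; one equivalent is spent on the free hydroxyl, so no ester competes with the ketone for the reagent. The new carbinol centre forms as both epimers, which is harmless because this carbon becomes sp2 in step 5.

Step 4
Reactants: 5 (6R)-3-methyl-6-(prop-1-en-2-yl)oct-1-yne-3,8-diol (C3 epimers)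
Product: 6 (3R)-6-hydroxy-6-methyl-3-(prop-1-en-2-yl)oct-7-yn-1-yl acetate (C6 epimers)
Conditions: Ac2O (1.2 equiv), pyridine, CH2Cl2, 0 °C → rt
Reagents that add atoms: acetic anhydride, CC(=O)OC(C)=O
Why: Acylation without a nucleophilic catalyst discriminates on steric grounds: the primary hydroxyl is acetylated and the tertiary propargylic hydroxyl stays free for step 5. The acetate is chosen because it is inert to the acids of steps 5 and 7 and makes the arm oxygen non-nucleophilic.

Step 5
Reactants: 6 (3R)-6-hydroxy-6-methyl-3-(prop-1-en-2-yl)oct-7-yn-1-yl acetate (C6 epimers); 7 2-methoxypropene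
Product: 10 (3R)-6-methyl-10-oxo-3-(prop-1-en-2-yl)undeca-6,7-dien-1-yl acetate (allene epimers), via mixed methyl ketal 8 (not isolated), via propargyl isopropenyl ether 9 (not isolated)
Conditions: 7 (5 equiv), p-TsOH·H2O (0.3 mol %), hydroquinone (trace), sealed vessel, 100 °C; Et3N quench
Reagents that add atoms: none
Why: Saucy–Marbet rearrangement: acid-catalysed addition of the tertiary propargylic alcohol to 7 gives ketal 8, loss of methanol gives ether 9, and its [3,3] sigmatropic shift forms the C7–C8 bond and the β-allenic ketone. The acetate and the isopropenyl group should be inert to the trace of acid.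

Step 6
Reactants: 10 (3R)-6-methyl-10-oxo-3-(prop-1-en-2-yl)undeca-6,7-dien-1-yl acetate (allene epimers)
Product: 11 (3E,5E,9R)-9-(2-acetoxyethyl)-6,10-dimethylundeca-3,5,10-trien-2-one
Conditions: DBU (0.2 equiv), PhMe, 0 °C → rt; chromatography on AgNO3-impregnated SiO2
Reagents that add atoms: none
Why: Base-mediated prototropic isomerisation of a β-allenic ketone to the conjugated dienone: the amidine removes a proton α to the ketone and reprotonation at the central allene carbon gives the dienone, in an aprotic medium that spares the acetate. C3=C4 should form E, but C5=C6 forms as both geometric isomers; the 5E form is separated and the remainder is re-equilibrated (I2 cat., light) and passed through the separation again.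

Step 7
Reactants: 11 (3E,5E,9R)-9-(2-acetoxyethyl)-6,10-dimethylundeca-3,5,10-trien-2-one
Product: 14 2-[(1R,5R)-4,6,6-trimethyl-5-[(1E)-3-oxobut-1-en-1-yl]cyclohex-3-en-1-yl]ethyl acetate (cis-2-(2-acetoxyethyl)-α-ionone; carotenoid numbering 2R,6R), via C1 tertiary cation 12 (not isolated), via C5 ring cation 13 (not isolated)
Conditions: BF3·OEt2 (2 equiv), H2O (ca. 0.1 equiv as proton source), CH2Cl2, −30 → 0 °C; aq. NaHCO3
Reagents that add atoms: none
Why: The Brønsted acid formed from BF3 and water protonates the CH2 terminus of the isopropenyl group, the only isolated and electron-rich alkene, in the Markovnikov sense to give cation 12; C6 of the C5=C6 bond then bonds to C1 and leaves the tertiary cation 13, which loses a proton from C4 to give the C4=C5 alkene. The closest known reaction is the acid-mediated cyclisation of pseudoionone to α-ionone and of pseudoirones to α-irones; the difference is only that the same kind of tertiary cation is reached from a 1,1-disubstituted alkene. The single ring is closed in the 6-endo-trig mode with respect to the C5=C6 bond, since C5 stays in the ring. The new stereocentre C6 is controlled by the C2 centre from limonene: in a chair-like transition state the C2 arm should sit equatorial and the E geometry of C5=C6 places C7 equatorial, so arm and side chain end up cis (2R,6R). The step needs proton loss from C4 and not from C6 or the C5 methyl, for which the weakly basic counter-ion and the low temperature are chosen. It needs the arm oxygen to stay out of the reaction, which the acetate secures, since a free hydroxyl would be expected to close an oxolane onto C1. It also needs ring closure to be faster than loss of the C2 proton from cation 12, which would erase the C2 centre; the intramolecular six-membered closure in a non-basic medium should favour this. C7=C8 and the carbonyl groups are electron-poor and take no part.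

Step 8
Reactants: 14 2-[(1R,5R)-4,6,6-trimethyl-5-[(1E)-3-oxobut-1-en-1-yl]cyclohex-3-en-1-yl]ethyl acetate
Product: 15 2-[(1R,5R)-5-[(1E)-3-hydroxy-3-methylpenta-1,4-dien-1-yl]-4,6,6-trimethylcyclohex-3-en-1-yl]ethan-1-ol (carbinol epimers)
Conditions: CH2=CHMgBr (4.5 equiv), THF, −20 °C → rt; aq. NH4Cl
Reagents that add atoms: vinylmagnesium bromide, C=C[Mg]Br
Why: Grignard 1,2-addition to the enone carbonyl, the usual entry to vinyl ionols; the surplus reagent also removes the acetate as a volatile carbinol, so no alkoxide is needed while C6–H is still γ to a carbonyl. Placing this step first masks the ketone before the arm is oxidised and olefinated; the new carbinol centre (both epimers) is lost in step 11.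

Step 9
Reactants: 15 2-[(1R,5R)-5-[(1E)-3-hydroxy-3-methylpenta-1,4-dien-1-yl]-4,6,6-trimethylcyclohex-3-en-1-yl]ethan-1-ol (carbinol epimers)
Product: 16 2-[(1R,5R)-5-[(1E)-3-hydroxy-3-methylpenta-1,4-dien-1-yl]-4,6,6-trimethylcyclohex-3-en-1-yl]acetaldehyde (carbinol epimers)
Conditions: Dess–Martin periodinane (1.3 equiv), pyridine (4 equiv), CH2Cl2, 0 °C → rt; aq. Na2S2O3/NaHCO3
Reagents that add atoms: none
Why: Dess–Martin oxidation of the primary alcohol to the aldehyde; the tertiary alcohol cannot be oxidised, and the pyridine buffer keeps it from ionising in the acetic acid that is set free.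

Step 10
Reactants: 16 2-[(1R,5R)-5-[(1E)-3-hydroxy-3-methylpenta-1,4-dien-1-yl]-4,6,6-trimethylcyclohex-3-en-1-yl]acetaldehyde (carbinol epimers)
Product: 17 (1E)-3-methyl-1-[(1R,5S)-2,6,6-trimethyl-5-(3-methylbut-2-en-1-yl)cyclohex-2-en-1-yl]penta-1,4-dien-3-ol (carbinol epimers)
Conditions: i-PrPPh3+ I− (1.6 equiv), n-BuLi (1.5 equiv), THF, 0 °C; then 16, −78 °C → rt
Reagents that add atoms: isopropyltriphenylphosphonium iodide, CC(C)[P+](c1ccccc1)(c1ccccc1)c1ccccc1.[I-]
Why: Wittig olefination with the non-stabilised isopropylidene ylide turns CH2–CHO into the prenyl group; there is no E/Z question because the new alkene carbon carries two methyls. The tertiary alcohol is far less acidic than the phosphonium salt and should be left alone by the ylide.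

Step 11
Reactants: 17 (1E)-3-methyl-1-[(1R,5S)-2,6,6-trimethyl-5-(3-methylbut-2-en-1-yl)cyclohex-2-en-1-yl]penta-1,4-dien-3-ol (carbinol epimers)
Product: 18 [(2E,4E)-3-methyl-5-[(1R,5S)-2,6,6-trimethyl-5-(3-methylbut-2-en-1-yl)cyclohex-2-en-1-yl]penta-2,4-dien-1-yl]triphenylphosphonium bromide
Conditions: PPh3·HBr (1.05 equiv), MeOH, rt; crystallisation
Reagents that add atoms: triphenylphosphine hydrobromide, [Br-].[PH+](c1ccccc1)(c1ccccc1)c1ccccc1
Why: The acid ionises the tertiary, doubly allylic alcohol to a pentadienyl cation that PPh3 captures at the unhindered primary terminus C11 (allylic transposition), as in the preparation of ionylidene-ethyl phosphonium salts. The phosphine, present in stoichiometric amount, should outcompete the prenyl alkene for this stabilised cation, and the weak acid should not protonate the isolated trisubstituted alkenes; the 9E salt is purified by crystallisation.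

Step 12
Reactants: 14 2-[(1R,5R)-4,6,6-trimethyl-5-[(1E)-3-oxobut-1-en-1-yl]cyclohex-3-en-1-yl]ethyl acetate
Product: 19 (3E)-4-[(1S,5R)-5-(2-hydroxyethyl)-2,6,6-trimethylcyclohex-2-en-1-yl]but-3-en-2-one (trans; carotenoid numbering 2R,6S)
Conditions: NaOMe (0.5 equiv), MeOH, rt (monitored); AcOH quench
Reagents that add atoms: none
Why: Methoxide removes the acetate by transesterification and reversibly deprotonates C6–H, which is γ to the enone carbonyl; reprotonation at C6 should equilibrate the epimers toward the trans isomer, in which the C6 side chain is pseudoaxial (away from the C5 methyl) and the C2 arm equatorial, the behaviour known for the 2-methyl analogues (α-irones). C2 is not acidic and keeps its configuration; the reaction is stopped before the slower protonation at C4 can move the ring alkene into conjugation, and unconverted cis material is separated and returned.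

Step 13
Reactants: 19 (3E)-4-[(1S,5R)-5-(2-hydroxyethyl)-2,6,6-trimethylcyclohex-2-en-1-yl]but-3-en-2-one
Product: 20 2-[(1R,5S)-5-[(1E)-3-hydroxy-3-methylpenta-1,4-dien-1-yl]-4,6,6-trimethylcyclohex-3-en-1-yl]ethan-1-ol (carbinol epimers)
Conditions: CH2=CHMgBr (3.5 equiv), THF, −20 °C → rt; aq. NH4Cl
Reagents that add atoms: vinylmagnesium bromide, C=C[Mg]Br
Why: Grignard 1,2-addition to the enone carbonyl as in step 8; one equivalent is consumed by the primary hydroxyl. The carbinol centre forms as both epimers and is lost in step 16.

Step 14
Reactants: 20 2-[(1R,5S)-5-[(1E)-3-hydroxy-3-methylpenta-1,4-dien-1-yl]-4,6,6-trimethylcyclohex-3-en-1-yl]ethan-1-ol (carbinol epimers)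
Product: 21 2-[(1R,5S)-5-[(1E)-3-hydroxy-3-methylpenta-1,4-dien-1-yl]-4,6,6-trimethylcyclohex-3-en-1-yl]acetaldehyde (carbinol epimers)
Conditions: Dess–Martin periodinane (1.3 equiv), pyridine (4 equiv), CH2Cl2, 0 °C → rt; aq. Na2S2O3/NaHCO3
Reagents that add atoms: none
Why: Dess–Martin oxidation of the primary alcohol as in step 9; the buffered, non-basic conditions leave the tertiary allylic alcohol and both ring stereocentres untouched.

Step 15
Reactants: 21 2-[(1R,5S)-5-[(1E)-3-hydroxy-3-methylpenta-1,4-dien-1-yl]-4,6,6-trimethylcyclohex-3-en-1-yl]acetaldehyde (carbinol epimers)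
Product: 22 ethyl (2E)-4-[(1R,5S)-5-[(1E)-3-hydroxy-3-methylpenta-1,4-dien-1-yl]-4,6,6-trimethylcyclohex-3-en-1-yl]-2-methylbut-2-enoate (carbinol epimers)
Conditions: Ph3P=C(CH3)CO2Et (1.3 equiv), CH2Cl2, rt
Reagents that add atoms: ethyl 2-(triphenyl-λ5-phosphanylidene)propanoate, CCOC(=O)C(C)=P(c1ccccc1)(c1ccccc1)c1ccccc1
Why: Wittig reaction of a stabilised α-methyl ester ylide with an aldehyde, which is reliably E-selective and sets the geometry of the ring-B arm. The ester is the masked allylic alcohol: it is inert to the acid of step 16, whereas a free primary allylic alcohol would itself be converted into a phosphonium salt.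

Step 16
Reactants: 22 ethyl (2E)-4-[(1R,5S)-5-[(1E)-3-hydroxy-3-methylpenta-1,4-dien-1-yl]-4,6,6-trimethylcyclohex-3-en-1-yl]-2-methylbut-2-enoate (carbinol epimers)
Product: 23 [(2E,4E)-5-[(1S,5R)-5-[(2E)-4-ethoxy-3-methyl-4-oxobut-2-en-1-yl]-2,6,6-trimethylcyclohex-2-en-1-yl]-3-methylpenta-2,4-dien-1-yl]triphenylphosphonium bromide
Conditions: PPh3·HBr (1.05 equiv), EtOH, rt; crystallisation
Reagents that add atoms: triphenylphosphine hydrobromide, [Br-].[PH+](c1ccccc1)(c1ccccc1)c1ccccc1
Why: Acid-mediated ionisation of the tertiary allylic alcohol and capture of the pentadienyl cation by PPh3 at C11', as in step 11. The conjugated ester is neither protonated nor ionised under these conditions.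

Step 17
Reactants: 18 [(2E,4E)-3-methyl-5-[(1R,5S)-2,6,6-trimethyl-5-(3-methylbut-2-en-1-yl)cyclohex-2-en-1-yl]penta-2,4-dien-1-yl]triphenylphosphonium bromide; 24 (2E,4E,6E)-2,7-dimethylocta-2,4,6-trienedial
Product: 26 (2E,4E,6E,8E,10E,12E)-2,7,11-trimethyl-13-[(1R,5S)-2,6,6-trimethyl-5-(3-methylbut-2-en-1-yl)cyclohex-2-en-1-yl]trideca-2,4,6,8,10,12-hexaenal, via ring-A phosphorus ylide 25 (not isolated)
Conditions: 24 (3 equiv), 1,2-epoxybutane/EtOH, 70 °C, slow addition of 18; then n-heptane, 90 °C, dark, Ar
Reagents that add atoms: none
Why: Wittig olefination under base-free epoxide conditions: bromide opens the epoxide, the alkoxide so formed generates ylide 25, and this condenses with one formyl group of the dialdehyde, used in excess, to form C11=C12. Heating should equilibrate the 11Z isomer to E, and the absence of strong base spares the C6 centre.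

Step 18
Reactants: 23 [(2E,4E)-5-[(1S,5R)-5-[(2E)-4-ethoxy-3-methyl-4-oxobut-2-en-1-yl]-2,6,6-trimethylcyclohex-2-en-1-yl]-3-methylpenta-2,4-dien-1-yl]triphenylphosphonium bromide; 26 (2E,4E,6E,8E,10E,12E)-2,7,11-trimethyl-13-[(1R,5S)-2,6,6-trimethyl-5-(3-methylbut-2-en-1-yl)cyclohex-2-en-1-yl]trideca-2,4,6,8,10,12-hexaenal
Product: 28 ethyl (2E)-2-methyl-4-[(1R,5S)-4,6,6-trimethyl-5-[(1E,3E,5E,7E,9E,11E,13E,15E,17E)-3,7,12,16-tetramethyl-18-[(1R,5S)-2,6,6-trimethyl-5-(3-methylbut-2-en-1-yl)cyclohex-2-en-1-yl]octadeca-1,3,5,7,9,11,13,15,17-nonaen-1-yl]cyclohex-3-en-1-yl]but-2-enoate, via ring-B phosphorus ylide 27 (not isolated)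
Conditions: 1,2-epoxybutane/EtOH, 70 °C; then n-heptane, 90 °C, dark, Ar
Reagents that add atoms: none
Why: The second Wittig olefination forms C11'=C12' and completes the C50 skeleton; because the two ends are introduced one after the other, the unsymmetrical pair of end groups is obtained without statistical mixing. Thermal equilibration should give the all-E chain.

Step 19
Reactants: 28 ethyl (2E)-2-methyl-4-[(1R,5S)-4,6,6-trimethyl-5-[(1E,3E,5E,7E,9E,11E,13E,15E,17E)-3,7,12,16-tetramethyl-18-[(1R,5S)-2,6,6-trimethyl-5-(3-methylbut-2-en-1-yl)cyclohex-2-en-1-yl]octadeca-1,3,5,7,9,11,13,15,17-nonaen-1-yl]cyclohex-3-en-1-yl]but-2-enoate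
Product: 29 (2E)-2-methyl-4-[(1R,5S)-4,6,6-trimethyl-5-[(1E,3E,5E,7E,9E,11E,13E,15E,17E)-3,7,12,16-tetramethyl-18-[(1R,5S)-2,6,6-trimethyl-5-(3-methylbut-2-en-1-yl)cyclohex-2-en-1-yl]octadeca-1,3,5,7,9,11,13,15,17-nonaen-1-yl]cyclohex-3-en-1-yl]but-2-en-1-ol (the target)
Conditions: i-Bu2AlH (3 equiv), CH2Cl2, −78 °C, dark, Ar; aq. potassium sodium tartrate
Reagents that add atoms: none
Why: 1,2-Reduction of the α,β-unsaturated ester to the primary allylic alcohol with retention of the E geometry. The polyene and the isolated alkenes are inert to the aluminium hydride at low temperature.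

## Compound list

1 | (R)-(+)-limonene, (4R)-1-methyl-4-(prop-1-en-2-yl)cyclohex-1-ene | CC1=CC[C@H](C(C)=C)CC1 | starting material
2 | limonene secondary ozonide, (4R)-1-methyl-4-(prop-1-en-2-yl)-7,8,9-trioxabicyclo[4.2.1]nonane (bridgehead epimers, not isolated) | CC12CC[C@@H](C(C)=C)CC(OO1)O2 | intermediate
3 | (3R)-6-oxo-3-(prop-1-en-2-yl)heptanal | O=CC[C@H](C(C)=C)CCC(C)=O | intermediate
4 | (5R)-7-hydroxy-5-(prop-1-en-2-yl)heptan-2-one | OCC[C@H](C(C)=C)CCC(C)=O | intermediate
5 | (6R)-3-methyl-6-(prop-1-en-2-yl)oct-1-yne-3,8-diol (C3 epimers) | OCC[C@H](C(C)=C)CCC(C)(O)C#C | intermediate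
6 | (3R)-6-hydroxy-6-methyl-3-(prop-1-en-2-yl)oct-7-yn-1-yl acetate (C6 epimers) | CC(=O)OCC[C@H](C(C)=C)CCC(C)(O)C#C | intermediate
7 | 2-methoxypropene | COC(C)=C | starting material
8 | mixed methyl ketal, (3R)-6-[(2-methoxypropan-2-yl)oxy]-6-methyl-3-(prop-1-en-2-yl)oct-7-yn-1-yl acetate (not isolated) | CC(=O)OCC[C@H](C(C)=C)CCC(C)(OC(C)(C)OC)C#C | intermediate
9 | propargyl isopropenyl ether, (3R)-6-methyl-3-(prop-1-en-2-yl)-6-(prop-1-en-2-yloxy)oct-7-yn-1-yl acetate (not isolated) | CC(=O)OCC[C@H](C(C)=C)CCC(C)(OC(C)=C)C#C | intermediate
10 | (3R)-6-methyl-10-oxo-3-(prop-1-en-2-yl)undeca-6,7-dien-1-yl acetate (allene epimers) | CC(=O)OCC[C@H](C(C)=C)CCC(C)=C=CCC(C)=O | intermediate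
11 | (3E,5E,9R)-9-(2-acetoxyethyl)-6,10-dimethylundeca-3,5,10-trien-2-one | CC(=O)OCC[C@H](C(C)=C)CC/C(C)=C/C=C/C(C)=O | intermediate
12 | C1 tertiary cation from protonation of the isopropenyl group of 11 (not isolated) | CC(=O)OCC[C@H]([C+](C)C)CC/C(C)=C/C=C/C(C)=O | intermediate
13 | C5 ring cation after C1–C6 bond formation (not isolated) | CC(=O)OCC[C@H]1CC[C+](C)[C@@H](/C=C/C(C)=O)C1(C)C | intermediate
14 | 2-[(1R,5R)-4,6,6-trimethyl-5-[(1E)-3-oxobut-1-en-1-yl]cyclohex-3-en-1-yl]ethyl acetate; cis-2-(2-acetoxyethyl)-α-ionone, (2R,6R) in carotenoid numbering | CC(=O)OCC[C@H]1CC=C(C)[C@@H](/C=C/C(C)=O)C1(C)C | intermediate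
15 | 2-[(1R,5R)-5-[(1E)-3-hydroxy-3-methylpenta-1,4-dien-1-yl]-4,6,6-trimethylcyclohex-3-en-1-yl]ethan-1-ol (carbinol epimers) | OCC[C@H]1CC=C(C)[C@@H](/C=C/C(C)(O)C=C)C1(C)C | intermediate
16 | 2-[(1R,5R)-5-[(1E)-3-hydroxy-3-methylpenta-1,4-dien-1-yl]-4,6,6-trimethylcyclohex-3-en-1-yl]acetaldehyde (carbinol epimers) | O=CC[C@H]1CC=C(C)[C@@H](/C=C/C(C)(O)C=C)C1(C)C | intermediate
17 | (1E)-3-methyl-1-[(1R,5S)-2,6,6-trimethyl-5-(3-methylbut-2-en-1-yl)cyclohex-2-en-1-yl]penta-1,4-dien-3-ol (carbinol epimers) | CC(C)=CC[C@H]1CC=C(C)[C@@H](/C=C/C(C)(O)C=C)C1(C)C | intermediate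
18 | [(2E,4E)-3-methyl-5-[(1R,5S)-2,6,6-trimethyl-5-(3-methylbut-2-en-1-yl)cyclohex-2-en-1-yl]penta-2,4-dien-1-yl]triphenylphosphonium bromide | CC(C)=CC[C@H]1CC=C(C)[C@@H](/C=C/C(C)=C/C[P+](c2ccccc2)(c2ccccc2)c2ccccc2)C1(C)C.[Br-] | intermediate
19 | (3E)-4-[(1S,5R)-5-(2-hydroxyethyl)-2,6,6-trimethylcyclohex-2-en-1-yl]but-3-en-2-one; trans, (2R,6S) in carotenoid numbering | OCC[C@H]1CC=C(C)[C@H](/C=C/C(C)=O)C1(C)C | intermediate
20 | 2-[(1R,5S)-5-[(1E)-3-hydroxy-3-methylpenta-1,4-dien-1-yl]-4,6,6-trimethylcyclohex-3-en-1-yl]ethan-1-ol (carbinol epimers) | OCC[C@H]1CC=C(C)[C@H](/C=C/C(C)(O)C=C)C1(C)C | intermediate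
21 | 2-[(1R,5S)-5-[(1E)-3-hydroxy-3-methylpenta-1,4-dien-1-yl]-4,6,6-trimethylcyclohex-3-en-1-yl]acetaldehyde (carbinol epimers) | O=CC[C@H]1CC=C(C)[C@H](/C=C/C(C)(O)C=C)C1(C)C | intermediate
22 | ethyl (2E)-4-[(1R,5S)-5-[(1E)-3-hydroxy-3-methylpenta-1,4-dien-1-yl]-4,6,6-trimethylcyclohex-3-en-1-yl]-2-methylbut-2-enoate (carbinol epimers) | CCOC(=O)/C(C)=C/C[C@H]1CC=C(C)[C@H](/C=C/C(C)(O)C=C)C1(C)C | intermediate
23 | [(2E,4E)-5-[(1S,5R)-5-[(2E)-4-ethoxy-3-methyl-4-oxobut-2-en-1-yl]-2,6,6-trimethylcyclohex-2-en-1-yl]-3-methylpenta-2,4-dien-1-yl]triphenylphosphonium bromide | CCOC(=O)/C(C)=C/C[C@H]1CC=C(C)[C@H](/C=C/C(C)=C/C[P+](c2ccccc2)(c2ccccc2)c2ccccc2)C1(C)C.[Br-] | intermediate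
24 | (2E,4E,6E)-2,7-dimethylocta-2,4,6-trienedial | O=C/C(C)=C/C=C/C=C(C)/C=O | starting material
25 | ring-A phosphorus ylide from 18 (not isolated) | CC(C)=CC[C@H]1CC=C(C)[C@@H](/C=C/C(C)=C/C=P(c2ccccc2)(c2ccccc2)c2ccccc2)C1(C)C | intermediate
26 | (2E,4E,6E,8E,10E,12E)-2,7,11-trimethyl-13-[(1R,5S)-2,6,6-trimethyl-5-(3-methylbut-2-en-1-yl)cyclohex-2-en-1-yl]trideca-2,4,6,8,10,12-hexaenal | CC(C)=CC[C@H]1CC=C(C)[C@@H](/C=C/C(C)=C/C=C/C(C)=C/C=C/C=C(C)/C=O)C1(C)C | intermediate
27 | ring-B phosphorus ylide from 23 (not isolated) | CCOC(=O)/C(C)=C/C[C@H]1CC=C(C)[C@H](/C=C/C(C)=C/C=P(c2ccccc2)(c2ccccc2)c2ccccc2)C1(C)C | intermediate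
28 | ethyl ester of the target skeleton, ethyl (2E)-2-methyl-4-[(1R,5S)-4,6,6-trimethyl-5-[(all-E)-3,7,12,16-tetramethyl-18-[(1R,5S)-2,6,6-trimethyl-5-(3-methylbut-2-en-1-yl)cyclohex-2-en-1-yl]octadeca-1,3,5,7,9,11,13,15,17-nonaen-1-yl]cyclohex-3-en-1-yl]but-2-enoate | CC(C)=CC[C@H]1CC=C(C)[C@@H](/C=C/C(C)=C/C=C/C(C)=C/C=C/C=C(C)/C=C/C=C(C)/C=C/[C@H]2C(C)=CC[C@H](C/C=C(\C)C(=O)OCC)C2(C)C)C1(C)C | intermediate
29 | CNP0304855.1, (2S,6R,2'R,6'S)-2-(3-methylbut-2-enyl)-2'-[(2E)-4-hydroxy-3-methylbut-2-enyl]-ε,ε-carotene | CC(C)=CC[C@H]1CC=C(C)[C@@H](/C=C/C(C)=C/C=C/C(C)=C/C=C/C=C(C)/C=C/C=C(C)/C=C/[C@H]2C(C)=CC[C@H](C/C=C(\C)CO)C2(C)C)C1(C)C | target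

## Step count and least certain steps

Total step count: 19. Longest linear sequence: 14 steps (steps 1–7, 8–11, 17, 18, 19; the ring-B branch through steps 12–16, 18, 19 is equally long).

**Step 7 (key step).** Three processes can go wrong.
- Proton loss from cation 13 may stray toward C6 or the C5 methyl, giving positional isomers of the ring alkene.
- Facial control in the ring closure may be incomplete. This costs little, because the cis and the trans epimer are both needed, for ring A and ring B.
- The C2 configuration may erode. Cation 12 carries a tertiary C–H next to the charge and faces a deactivated diene, so loss of the C2 proton (shift of the isopropenyl double bond to the tetrasubstituted position) or a 1,2-hydride shift could outrun ring closure. The enantiomeric purity of 14 would be checked at this point.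

Fallback: it sets out from 11 and comes back at 14, and replaces the free cation by a bridged one. Hg(OTf)2·PhNMe2 (MeNO2, −20 °C) adds to the isopropenyl CH2 in the Markovnikov sense; oxymercuration-type intermediates are known not to rearrange or lose the neighbouring proton, and C6 should close onto C1 as before. Work-up with aqueous NaCl gives the organomercurial 2-[(1R,5R)-6-(chloromercuriomethyl)-4,6-dimethyl-5-[(1E)-3-oxobut-1-en-1-yl]cyclohex-3-en-1-yl]ethyl acetate F1 (C1 epimers). Bu3SnH with a radical initiator (PhMe, 60 °C) replaces mercury by hydrogen, which turns the CH2HgCl group into the second C1 methyl and gives 14.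

**Step 12.** The epimerisation may be overtaken by migration of the ring double bond into conjugation, which would destroy C6, or it may stop at an unfavourable epimer ratio.

Fallback: it sets out from 10 and comes back at 20, and sets the trans relation by substrate control instead of enolisation. The isomerisation of step 6 also delivers the geometric isomer (3E,5Z,9R)-9-(2-acetoxyethyl)-6,10-dimethylundeca-3,5,10-trien-2-one F2. Under the conditions of step 7 its Z geometry should place C7 axial in the chair while the C2 arm stays equatorial. This should give 2-[(1R,5S)-4,6,6-trimethyl-5-[(1E)-3-oxobut-1-en-1-yl]cyclohex-3-en-1-yl]ethyl acetate F3, the trans epimer, directly. Excess CH2=CHMgBr, as in step 8, then gives 20.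

**Step 1.** Ozone may attack the isopropenyl group before the ring alkene is fully consumed, or conversion may be left incomplete to avoid this.

Fallback: it sets out from 1 and comes back at 3, and replaces ozone by epoxidation and glycol cleavage. m-Chloroperbenzoic acid (1.0 equiv, CH2Cl2, NaHCO3, 0 °C) epoxidises the trisubstituted alkene well before the isopropenyl group and gives (4R)-limonene 1,2-oxide F4 (cis/trans mixture). H5IO6 in THF/H2O opens the epoxide and cleaves the resulting glycol in one pot to 3.

**Step 17.** Olefination may occur at both formyl groups of the symmetrical dialdehyde, and the mono- and bis-adducts and recovered 24 may be hard to separate.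

Fallback: it sets out from 24 and comes back at 26, and differentiates the two ends before the coupling. Mono-acetalisation of 24 with 2,2-dimethylpropane-1,3-diol (1 equiv, pyridinium p-toluenesulfonate, CH2Cl2) gives (2E,4E,6E)-7-(5,5-dimethyl-1,3-dioxan-2-yl)-2-methylocta-2,4,6-trienal F5; unchanged 24 is recycled. Wittig reaction of 18 with F5 under the conditions of step 17 gives the C30 acetal 5,5-dimethyl-2-[(all-E)-6,10-dimethyl-12-[(1R,5S)-2,6,6-trimethyl-5-(3-methylbut-2-en-1-yl)cyclohex-2-en-1-yl]dodeca-1,3,5,7,9,11-hexaen-2-yl]-1,3-dioxane F6. Mild hydrolysis (pyridinium p-toluenesulfonate, wet acetone) gives 26.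

## Further compounds

F1 | step 7 | 2-[(1R,5R)-6-(chloromercuriomethyl)-4,6-dimethyl-5-[(1E)-3-oxobut-1-en-1-yl]cyclohex-3-en-1-yl]ethyl acetate (C1 epimers) | CC(=O)OCC[C@H]1CC=C(C)[C@@H](/C=C/C(C)=O)C1(C)C[Hg]Cl
F2 | step 12 | (3E,5Z,9R)-9-(2-acetoxyethyl)-6,10-dimethylundeca-3,5,10-trien-2-one | CC(=O)OCC[C@H](C(C)=C)CC/C(C)=C\C=C\C(C)=O
F3 | step 12 | 2-[(1R,5S)-4,6,6-trimethyl-5-[(1E)-3-oxobut-1-en-1-yl]cyclohex-3-en-1-yl]ethyl acetate (trans-2-(2-acetoxyethyl)-α-ionone) | CC(=O)OCC[C@H]1CC=C(C)[C@H](/C=C/C(C)=O)C1(C)C
F4 | step 1 | (4R)-limonene 1,2-oxide (cis/trans mixture) | CC12CC[C@@H](C(C)=C)CC1O2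
F5 | step 17 | (2E,4E,6E)-7-(5,5-dimethyl-1,3-dioxan-2-yl)-2-methylocta-2,4,6-trienal | O=C/C(C)=C/C=C/C=C(C)/C1OCC(C)(C)CO1
F6 | step 17 | 5,5-dimethyl-2-[(all-E)-6,10-dimethyl-12-[(1R,5S)-2,6,6-trimethyl-5-(3-methylbut-2-en-1-yl)cyclohex-2-en-1-yl]dodeca-1,3,5,7,9,11-hexaen-2-yl]-1,3-dioxane | CC(C)=CC[C@H]1CC=C(C)[C@@H](/C=C/C(C)=C/C=C/C(C)=C/C=C/C=C(C)/C2OCC(C)(C)CO2)C1(C)C
A1 | alternative 1 | cis-6-(benzyloxymethyl)-2,2,5-trimethylcyclohex-4-ene-1-carboxylic acid | OC(=O)[C@H]1CC=C(C)[C@@H](COCc2ccccc2)C1(C)C
A2 | alternative 1 | 5-(benzyloxymethyl)-6-ethenyl-4,4,6-trimethyloxan-2-one (vinyl and benzyloxymethyl trans) | O=C1CC(C)(C)[C@H](COCc2ccccc2)[C@@](C)(C=C)O1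
A3 | alternative 2 | methyl 7-(tert-butyldimethylsilyloxy)-8,8-dimethylbicyclo[3.2.1]octa-2,6-diene-2-carboxylate | C3[C@H]1CC=C(C(=O)OC)[C@@H](C=3O[Si](C)(C)C(C)(C)C)C1(C)C
A4 | alternative 2 | methyl 2-diazobut-3-enoate | C=CC(=[N+]=[N-])C(=O)OC
A5 | alternative 2 | 2-(tert-butyldimethylsilyloxy)-5,5-dimethylcyclopenta-1,3-diene | CC1(C)C=CC(O[Si](C)(C)C(C)(C)C)=C1
A6 | alternative 3 | trans-2-allyl-α-cyclogeranyl benzyl ether | c1ccccc1COC[C@H]2C(C)=CC[C@H](CC=C)C2(C)C
A7 | alternative 3 | benzyl 3,3-dimethyl-2-(prop-1-en-2-yl)-4-(prop-2-en-1-yl)hept-6-en-1-yl ether (chain C2 configured as C6 of ring B) | c1ccccc1COC[C@@H](C(C)=C)C(C)(C)C(CC=C)CC=C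
A8 | alternative 3 | benzyl 3-(cyclopent-3-en-1-yl)-3-methyl-2-(prop-1-en-2-yl)butyl ether | c1ccccc1COC[C@@H](C(C)=C)C(C)(C)C1CC=CC1
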